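**Assumption:** the SMILES encodes natural (2R,4′R,8′R)-β-tocopherol; natural (E,7R,11R)-phytol and L-(S)-lactic acid of high ee are the purchased chiral materials.

## Retrosynthetic overview

1. β-Tocopherol ⇒ β-tocopherylquinone by reductive cyclodehydration (O1–C8a). This pyran ring is the only ring formed and it is closed last; the carbocycle is bought as 2,5-dimethyl-1,4-benzoquinone.
2. β-Tocopherylquinone ⇒ (3R,7R,11R)-isophytol + 2,5-dimethylbenzoquinone. The C4–C4a bond is made by a visible-light deboronative radical alkylation of the quinone.
3. Isophytol ⇒ lactate-derived dioxolanone + C16 iodide, by enolate alkylation (C2–C1′) and then methylenation (C3=C4). C2 is the carbinol carbon of L-lactic acid.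
4. C16 iodide ⇒ natural phytol (ozonolysis, Baeyer–Villiger, ester-to-iodide). C4′ and C8′ are phytol C7 and C11, never touched.

## Route

**Step 1**
Reactants: 1, natural (2E,7R,11R)-phytol
Product: 2, (6R,10R)-6,10,14-trimethylpentadecan-2-one (phytone)
Conditions: O3, CH2Cl2/MeOH, −78 °C; then Me2S, −78 °C → rt
Reagents that add atoms: ozone, [O-][O+]=O
Why: Ozonolysis cleaves the only C=C; the two stereocentres sit four and eight carbons from the new carbonyl and cannot epimerise.

**Step 2**
Reactants: 2, phytone
Product: 3, (4R,8R)-4,8,12-trimethyltridecyl acetate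
Conditions: CF3CO3H [(CF3CO)2O, urea·H2O2], Na2HPO4, CH2Cl2, 0 °C → rt
Reagents that add atoms: trifluoroperacetic acid, OOC(=O)C(F)(F)F
Why: Baeyer–Villiger oxidation; the primary alkyl group migrates in preference to methyl, excising C2/C3 of phytol and leaving the C16 chain as its acetate.

**Step 3**
Reactants: 3, C16 acetate
Product: 4, (4R,8R)-1-iodo-4,8,12-trimethyltridecane
Conditions: TMSCl, NaI (in situ Me3SiI), MeCN, 80 °C
Reagents that add atoms: iodotrimethylsilane, C[Si](C)(C)I
Why: Silyl iodide ester cleavage: the carbonyl is O-silylated and iodide displaces acetate at the primary carbon (SN2), giving the alkylating agent without a separate hydrolysis step.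

**Step 4**
Reactants: 5, (S)-lactic acid; 6, pivalaldehyde
Product: 7, (2S,5S)-2-tert-butyl-5-methyl-1,3-dioxolan-4-one (cis)
Conditions: cat. p-TsOH/H2SO4, pentane, reflux (Dean–Stark); recrystallise from pentane/Et2O at −78 °C to cis ≥ 98:2
Reagents that add atoms: none (both components are the listed reactants)
Why: Seebach acetalisation; the lactate stereocentre directs the new acetal carbon cis (about 4:1, upgraded by crystallisation), and this acetal centre stores the chirality for the next step.

**Step 5**
Reactants: 7, dioxolanone (1.5 equiv); 4, C16 iodide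
Product: 8, (2S,5R)-2-tert-butyl-5-methyl-5-[(4R,8R)-4,8,12-trimethyltridecyl]-1,3-dioxolan-4-one
Conditions: LDA, THF, −78 °C; then 4, DMPU, −78 → −30 °C
Reagents that add atoms: none
Why: Seebach self-regeneration of stereocentres: the planar lithium enolate is alkylated (SN2) anti to the tert-butyl group, so the chain takes the place of the original lactate hydrogen with net retention and creates the quaternary carbinol carbon (future C2, R).

**Step 6**
Reactants: 8
Product: 9, (2S,4RS,5R)-2-tert-butyl-5-methyl-5-[(4R,8R)-4,8,12-trimethyltridecyl]-1,3-dioxolan-4-ol (lactol, anomeric mixture)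
Conditions: DIBAL-H (1.2 equiv), toluene, −78 °C; Rochelle salt work-up
Reagents that add atoms: none
Why: DIBAL partial reduction of the lactone-type carbonyl stops at the aluminium hemiacetal at −78 °C; the adjacent quaternary centre cannot epimerise.

**Step 7**
Reactants: 9
Product: 10, (3R,7R,11R)-3,7,11,15-tetramethylhexadec-1-en-3-ol [(3R,7R,11R)-isophytol]
Conditions: Ph3P=CH2 (3.5 equiv, from Ph3PCH3Br/KOt-Bu), THF, 0 °C → rt
Reagents that add atoms: methylenetriphenylphosphorane, C=P(c1ccccc1)(c1ccccc1)c1ccccc1
Why: Wittig methylenation of a lactol: base opens the hemiacetal to the α-alkoxido aldehyde (pivalaldehyde is expelled and consumed by excess ylide), which is methylenated to the tertiary vinyl carbinol with no bond to the stereocentre broken.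

**Step 8**
Reactants: 10, (3R,7R,11R)-isophytol; 11, 2,5-dimethyl-1,4-benzoquinone
Product: 12, 2-[(3R,7R,11R)-3-hydroxy-3,7,11,15-tetramethylhexadecyl]-3,6-dimethyl-1,4-benzoquinone (β-tocopherylquinone)
Conditions: i) HBpin (1.1 equiv), [Ir(cod)Cl]2 (1.5 mol %), dppe (3 mol %), CH2Cl2, rt; evaporate; ii) KOt-Bu (1.0 equiv), MeCN/PhCF3, 0 °C; then 11 (2.2 equiv), 450 nm LEDs, 15 °C, Ar; air work-up
Reagents that add atoms: none (HBpin contributes only H; boron is not retained)
Why: Proposed new method: after standard Ir-catalysed anti-Markovnikov hydroboration, the alkoxide closes onto boron to give an alkoxy-boronate "ate" complex (Eox about +1 V), blue-light n→π* excitation of 11 gives its triplet (E*red about +1.6 V vs SCE) which oxidises the ate complex by SET, C–B homolysis releases the primary C4 radical while the tertiary oxygen stays masked as a borate (no alkoxy-radical β-scission), the radical adds to one of the two equivalent unsubstituted ring carbons of ground-state 11 (one regioisomer), and the adduct radical is reduced by the quinone radical anion to the alkylhydroquinone, which excess 11/air re-oxidises to 12 with C2 untouched; the closest known chemistry is the thermal radical-chain alkylation of benzoquinones by trialkylboranes and B-alkylcatecholboranes, Ag(I)/persulfate alkylation of quinones with boronic acids, and photoredox radical generation from Lewis-base-activated boronic esters.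

**Step 9**
Reactants: 12, β-tocopherylquinone
Product: 13, (2R,4′R,8′R)-β-tocopherol
Conditions: H2 (1 atm), 10% Pd/C, EtOAc, rt; filter under Ar; then p-TsOH·H2O (10 mol %), toluene, 70 °C
Reagents that add atoms: none
Why: Hydrogenation to the hydroquinone followed by acid-catalysed cyclodehydration of a tocopherylhydroquinone under mild, non-halide conditions, where the tertiary hydroxyl is the nucleophile toward the ring carbon (keto tautomer/hemiketal) and the aryl C–OH oxygen is the one lost, so the C2–O bond is never broken and the (R) configuration is retained while the pyran ring closes (strongly ionising HX/ZnCl2 conditions, which go through the tertiary halide or cation, are avoided).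

## Compound list

1 | (2E,7R,11R)-phytol | CC(C)CCC[C@@H](C)CCC[C@@H](C)CCC/C(C)=C/CO | starting material
2 | (6R,10R)-6,10,14-trimethylpentadecan-2-one | CC(=O)CCC[C@H](C)CCC[C@H](C)CCCC(C)C | intermediate
3 | (4R,8R)-4,8,12-trimethyltridecyl acetate | CC(=O)OCCC[C@H](C)CCC[C@H](C)CCCC(C)C | intermediate
4 | (4R,8R)-1-iodo-4,8,12-trimethyltridecane | ICCC[C@H](C)CCC[C@H](C)CCCC(C)C | intermediate
5 | (S)-lactic acid | C[C@H](O)C(=O)O | starting material
6 | pivalaldehyde | CC(C)(C)C=O | starting material
7 | (2S,5S)-2-tert-butyl-5-methyl-1,3-dioxolan-4-one | C[C@@H]1O[C@H](C(C)(C)C)OC1=O | intermediate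
8 | (2S,5R)-2-tert-butyl-5-methyl-5-[(4R,8R)-4,8,12-trimethyltridecyl]-1,3-dioxolan-4-one | C[C@]1(CCC[C@H](C)CCC[C@H](C)CCCC(C)C)O[C@H](C(C)(C)C)OC1=O | intermediate
9 | (2S,4RS,5R)-2-tert-butyl-5-methyl-5-[(4R,8R)-4,8,12-trimethyltridecyl]-1,3-dioxolan-4-ol | C[C@]1(CCC[C@H](C)CCC[C@H](C)CCCC(C)C)O[C@H](C(C)(C)C)OC1O | intermediate
10 | (3R,7R,11R)-3,7,11,15-tetramethylhexadec-1-en-3-ol | C=C[C@](C)(O)CCC[C@H](C)CCC[C@H](C)CCCC(C)C | intermediate
11 | 2,5-dimethyl-1,4-benzoquinone | CC1=CC(=O)C(C)=CC1=O | starting material
12 | 2-[(3R,7R,11R)-3-hydroxy-3,7,11,15-tetramethylhexadecyl]-3,6-dimethyl-1,4-benzoquinone | O=C1C(C)=CC(=O)C(C)=C1CC[C@](C)(O)CCC[C@H](C)CCC[C@H](C)CCCC(C)C | intermediate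
13 | (2R,4′R,8′R)-β-tocopherol | Cc1cc(O)c(C)c2c1O[C@](C)(CCC[C@H](C)CCC[C@H](C)CCCC(C)C)CC2 | target

## Summary

**Total steps:** 9, with no protecting-group steps.
**Longest linear sequence:** 8 (steps 1 → 2 → 3 → 5 → 6 → 7 → 8 → 9); step 4 is the one-step side branch.

**Steps most likely to fail, with fallbacks:**

1. **Step 8 (proposed photochemical quinone alkylation).** Risks are triplet-quinone H-abstraction from the chain, O- versus C-alkylation, and base sensitivity of the quinone. Fallback (known chemistry): 9-BBN hydroboration of 10 and B-alkyl Suzuki–Miyaura coupling with 1-bromo-2,5-dimethoxy-3,6-dimethylbenzene (PdCl2(dppf), K3PO4), then CAN oxidative demethylation to the same quinone 12.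
2. **Step 5 (alkylation of the thermally labile dioxolanone enolate with an unactivated long-chain iodide).** Fallback: alkylate 7 with the far more reactive tert-butyl bromoacetate, unmask the acid, and form C1′–C2′ by mixed Kolbe electrolysis with (4R,8R)-4,8,12-trimethyltridecanoic acid (from 3 by saponification and oxidation). The radical coupling leaves the β-quaternary centre intact and gives 8.
3. **Step 7 (Wittig on the lactol; possible α-ketol rearrangement of the hindered α-alkoxido aldehyde).** Fallback: LiAlH4 reduction of 8 to the (R)-1,2-diol, closure to the terminal epoxide (TsCl, then K2CO3), and opening at CH2 with the benzylic cuprate from 1-(chloromethyl)-2,5-dimethoxy-3,6-dimethylbenzene to form C3–C4 instead. CAN then gives 12, bypassing the vinyl carbinol and step 8.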